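**Retrosynthetic overview**
- Feature (labdane numbering): the cyclobutane (C8, C9, C14, C15) and ring D (C9, C11, C12, C13, C14) share the bond C9–C14. Without it they are one seven-membered ring (C8, C9, C11–C15) in which C9 and C14 are the β-carbons of a C12 cross-conjugated dienone.
- Key disconnection: C9–C14 together with C13–OH. Irradiation of the ring B-fused cyclohepta-2,6-dienone 14 in aqueous medium joins the β-carbons and water captures the oxyallyl intermediate, closing the cyclobutane and ring D at once.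
- Dienone 14 ⇒ ketone dehydrogenation (C9=C11) ⇒ ring-closing metathesis (C13=C14) ⇒ reductive allylation of a 7-oxo-8-ene (quaternary C8) ⇒ (+)-sclareolide (rings A and B, C1–C12, C17–C20). Allyl bromide supplies C14 and C15, isopropenylmagnesium bromide C13 and C16.
- After the key step: C12 deoxygenation (tosylhydrazone, Shapiro reaction, hydrogenation), C7 back to the ketone, 6β-acetoxy group by thermal rearrangement of the α-epoxide of the C6–C7 enol acetate.
- Ring order: rings A and B (from 1), seven-membered ring (step 8), cyclobutane and ring D together (step 10).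

Key step: step 10

Remark: labdane numbering is used throughout (C17 = methyl on C8, C18 and C19 on C4, C20 on C10; β = face of the C10 methyl). The configurations written for C9 in 5–12 and for C7 in 7–21 are the expected ones; both centres are removed later (steps 9 and 15) and do not bear on the target.

**Step 1**
Reactants: 1 (+)-sclareolide
Product: 2 methyl 13,14,15,16-tetranorlabd-8-en-12-oate
Conditions: conc. H2SO4, MeOH, reflux
Reagents that add atoms: methanol, CO
Why: Acid ionises the tertiary C8–O lactone bond, the cation loses a proton and the acid is esterified (E1 elimination, Fischer esterification); equilibration in acid favours the tetrasubstituted C8=C9 alkene, and C5 and C10 are not touched.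

**Step 2**
Reactants: 2 methyl 13,14,15,16-tetranorlabd-8-en-12-oate
Product: 3 methyl 7-oxo-13,14,15,16-tetranorlabd-8-en-12-oate
Conditions: CrO3, 3,5-dimethylpyrazole, CH2Cl2, −20 °C
Reagents that add atoms: chromium trioxide, O=[Cr](=O)=O
Why: Allylic oxidation by the CrO3–3,5-dimethylpyrazole complex should take the ring methylene C7, since C11 is deactivated by the ester and the C17 methyl reacts more slowly, and gives the conjugated enone.

**Step 3**
Reactants: 3 methyl 7-oxo-13,14,15,16-tetranorlabd-8-en-12-oate; 4 allyl bromide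
Product: 6 methyl 8α-allyl-7-oxo-13,14,15,16-tetranorlabdan-12-oate (8β-CH3; 9α-H), via lithium enolate 5 (not isolated)
Conditions: Li (2.2 equiv), t-BuOH (1.0 equiv), NH3(l)/THF, −78 °C; then allyl bromide (excess), −78 to −33 °C; NH4Cl
Reagents that add atoms: allyl bromide, C=CCBr
Why: Stork reductive alkylation: reduction of the enone gives only the C7–C8 enolate 5 (C9 protonated axially to 9α-H), and allyl bromide attacks C8 on the α face because the β face is 1,3-diaxial to the C10 methyl, which sets C8 with C17 β and allyl α; short exposure at −78 °C with a measured amount of lithium should spare the ester.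

**Step 4**
Reactants: 6 methyl 8α-allyl-7-oxo-13,14,15,16-tetranorlabdan-12-oate
Product: 7 methyl 8α-allyl-7β-hydroxy-13,14,15,16-tetranorlabdan-12-oate
Conditions: NaBH4, MeOH, 0 °C
Reagents that add atoms: none
Why: Hydride should add to C7 from the α face, since the β face is covered by the axial C17 methyl, giving the equatorial 7β-alcohol; the ester and the alkene are inert to NaBH4 at 0 °C.

**Step 5**
Reactants: 7 methyl 8α-allyl-7β-hydroxy-13,14,15,16-tetranorlabdan-12-oate
Product: 8 methyl 8α-allyl-7β-(tert-butyldimethylsilyloxy)-13,14,15,16-tetranorlabdan-12-oate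
Conditions: TBSOTf, 2,6-lutidine, CH2Cl2, 0 °C to rt
Reagents that add atoms: tert-butyldimethylsilyl triflate, CC(C)(C)[Si](C)(C)OS(=O)(=O)C(F)(F)F
Why: Silyl triflate silylation of a hindered secondary alcohol; the ether masks C7 through the organometallic, metathesis and photochemical steps.

**Step 6**
Reactants: 8 methyl 8α-allyl-7β-(tert-butyldimethylsilyloxy)-13,14,15,16-tetranorlabdan-12-oate
Product: 9 N-methoxy-N-methyl 8α-allyl-7β-(tert-butyldimethylsilyloxy)-13,14,15,16-tetranorlabdan-12-amide
Conditions: MeNH(OMe)·HCl, i-PrMgCl, THF, −20 to 0 °C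
Reagents that add atoms: N,O-dimethylhydroxylamine hydrochloride, CNOC.Cl
Why: Aminolysis of the methyl ester by the chloromagnesium amide of N,O-dimethylhydroxylamine (Weinreb amide formation); no stereocentre is affected.

**Step 7**
Reactants: 9 N-methoxy-N-methyl amide; 10 isopropenylmagnesium bromide
Product: 11 isopropenyl ketone C11H2–C12(=O)–C13(CH3)=CH2 (8α-allyl, 7β-OTBS, 9α-H)
Conditions: THF, 0 °C; poured into cold aq. NH4Cl
Reagents that add atoms: isopropenylmagnesium bromide, CC(=C)[Mg]Br
Why: Weinreb ketone synthesis: the chelated tetrahedral adduct holds until the quench, so one isopropenyl group is added and conjugate addition to the new enone is avoided.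

**Step 8**
Reactants: 11 isopropenyl ketone
Product: 12 6-6-7 tricyclic 13-en-12-one (ring C8–C15–C14=C13(CH3)–C12(=O)–C11H2–C9; 9α-H, 7β-OTBS)
Conditions: second-generation Grubbs catalyst (10 mol %), toluene (2 mM), 80 °C
Reagents that add atoms: none
Why: Ring-closing metathesis starts at the allyl terminus and closes onto the 1,1-disubstituted enone alkene to form the seven-membered ring (C8, C15, C14, C13, C12, C11, C9) with the C13=C14 bond; the two chains are trans-diequatorial on ring B and the quaternary C8 favours closure.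

**Step 9**
Reactants: 12 tricyclic 13-en-12-one
Product: 14 6-6-7 tricyclic cross-conjugated 9(11),13-dien-12-one (7β-OTBS), via lithium dienolate 13 (not isolated)
Conditions: LDA, THF, −78 °C; N-tert-butylbenzenesulfinimidoyl chloride, −78 °C
Reagents that add atoms: none
Why: Mukaiyama dehydrogenation: kinetic α′-deprotonation at C11 (C13 carries no hydrogen) gives dienolate 13, sulfur is attached at C11 and syn-elimination removes the 9α-hydrogen, forming C9=C11 and deleting the C9 stereocentre.

**Step 10**
Reactants: 14 tricyclic 9(11),13-dien-12-one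
Product: 16 tetracyclic 13-hydroxy-12-ketone (7β-OTBS), via oxyallyl zwitterion 15 (not isolated)
Conditions: hν (365 nm LEDs), MeCN/H2O (3:1), argon-sparged, 5 mM, 10 °C
Reagents that add atoms: water, O
Why: Proposed new method: n→π* excitation of the cross-conjugated dienone should lead to bonding between the two β-carbons C9 and C14 (formally a disrotatory 4π closure of the C9=C11–C12(=O)–C13=C14 unit) and, after intersystem crossing, to the oxyallyl zwitterion 15 spanning C11–C12–C13; water adds at C13, the more substituted and less hindered terminus, and the enol is protonated at C11. The closest known reactions are the photochemical β,β′-bonding of cross-conjugated cyclohexadienones, 4-pyranones and cycloocta-2,7-dienones with capture of the oxyallyl intermediate by a hydroxylic solvent; a cyclohepta-2,6-dienone closing to a bicyclo[3.2.0]heptanone with water capture has not been shown. The cyclobutane (C8, C9, C14, C15) closes by transannular 1,4-bonding across the seven-membered ring over the C8–C15 bridge, and ring D (C9, C11, C12, C13, C14) is closed by the same bond as the five-membered oxyallyl ring. C15 already sits on the α face of C8, so C14 can reach only the α face of C9 (cis 6-4 fusion, C11 β) and the bicyclo[3.2.0] unit must be cis-fused, which fixes C14; water approaches C13 from the side of the C14 hydrogen, away from C15, so the hydroxyl ends trans to C15. The step needs β,β′-bonding to outrun E/Z isomerisation with conjugate addition of water and 1,2-shifts of the zwitterion: the C9=C11 bond is exocyclic to ring B and cannot twist, the two-carbon bridge holds C9 and C14 close, and the high water content should trap the zwitterion quickly.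

**Step 11**
Reactants: 16 tetracyclic 13-hydroxy-12-ketone
Product: 17 C12 p-toluenesulfonylhydrazone of 16
Conditions: TsNHNH2, EtOH, 60 °C
Reagents that add atoms: p-toluenesulfonyl hydrazide, Cc1ccc(cc1)S(=O)(=O)NN
Why: Condensation of the cyclopentanone with tosylhydrazide gives the hydrazone with the N–N bond turned to C11, away from the quaternary C13; the silyl ether and the tertiary alcohol are stable.

**Step 12**
Reactants: 17 C12 p-toluenesulfonylhydrazone
Product: 19 tetracyclic 11-en-13-ol (C11=C12; 7β-OTBS), via vinyllithium 18 (not isolated)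
Conditions: LDA (4 equiv), THF, −78 °C to rt; H2O
Reagents that add atoms: none
Why: Shapiro reaction: after O- and N-deprotonation the only α-hydrogens, at C11, are removed, sulfinate and N2 are lost and the C12 vinyl anion is protonated, so the C12 oxygen leaves as a C11=C12 alkene while the C13–O bond is untouched.

**Step 13**
Reactants: 19 tetracyclic 11-en-13-ol
Product: 20 tetracyclic 13-ol 7β-silyl ether (C11H2–C12H2)
Conditions: H2 (1 atm), PtO2, EtOAc, rt
Reagents that add atoms: none
Why: Hydrogenation of the disubstituted cyclopentene creates no stereocentre; platinum is chosen to avoid hydrogenolysis of the allylic C13–O bond.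

**Step 14**
Reactants: 20 tetracyclic 13-ol 7β-silyl ether
Product: 21 tetracyclic 7β,13-diol
Conditions: TBAF, THF, 60 °C
Reagents that add atoms: none
Why: Fluoride cleaves the hindered secondary silyl ether; nothing else in 20 reacts.

**Step 15**
Reactants: 21 tetracyclic 7β,13-diol
Product: 22 tetracyclic 13-hydroxy-7-ketone
Conditions: DMP (1,1,1-triacetoxy-1,1-dihydro-1,2-benziodoxol-3(1H)-one), CH2Cl2, rt
Reagents that add atoms: none
Why: The periodinane oxidises the secondary C7 alcohol to the ketone; the tertiary C13 alcohol cannot be oxidised.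

**Step 16**
Reactants: 22 tetracyclic 13-hydroxy-7-ketone
Product: 23 13-O-trimethylsilyl ether of 22
Conditions: 1-(trimethylsilyl)imidazole, CH2Cl2, rt
Reagents that add atoms: 1-(trimethylsilyl)imidazole, C[Si](C)(C)n1ccnc1
Why: Silylation of the tertiary alcohol by a neutral silyl donor that does not enolise the ketone; it keeps the C13 oxygen from being acetylated in step 17.

**Step 17**
Reactants: 23 13-O-trimethylsilyl 7-ketone
Product: 25 C6–C7 enol acetate (7-acetoxy-6-ene, 13-OTMS), via lithium enolate 24 (not isolated)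
Conditions: LDA, THF, −78 to −30 °C; Ac2O, −78 to 0 °C
Reagents that add atoms: acetic anhydride, CC(=O)OC(C)=O
Why: C8 is quaternary, so deprotonation can give only the C6–C7 enolate 24, and acetic anhydride acylates it on oxygen (enol acetate formation).

**Step 18**
Reactants: 25 C6–C7 enol acetate
Product: 26 6α,7α-epoxy-7β-acetate (13-OTMS)
Conditions: dimethyldioxirane, acetone/CH2Cl2, −20 to 0 °C
Reagents that add atoms: dimethyldioxirane, CC1(C)OO1
Why: Epoxidation of the electron-rich enol acetate under neutral conditions should occur on the α face, as the β face is covered by the axial methyls C17, C19 and C20; this places the epoxide oxygen α at C6 and C7.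

**Step 19**
Reactants: 26 6α,7α-epoxy-7β-acetate
Product: 28 CNP0330581.1 (6β-acetoxy-13-hydroxy tetracyclic 7-ketone), via silyl ether 27 (not isolated)
Conditions: toluene, 120 °C (sealed, base-washed glass); concentrate; PPTS (cat.), MeOH, 0 °C
Reagents that add atoms: none
Why: Thermal enol ester epoxide rearrangement: the acetate carbonyl oxygen on the β face of C7 attacks C6 from the rear as the C6–O epoxide bond breaks and C7 becomes the ketone, so the acetoxy group arrives at C6 with inversion (6β-OAc, 6α-H); neutral heating avoids the acid-catalysed path with retention, and mild methanolysis then removes the trimethylsilyl group without epimerising C6.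

**Compound list**
1 | (+)-sclareolide | O=C1C[C@@H]2[C@@]3(C)CCCC(C)(C)[C@@H]3CC[C@@]2(C)O1 | starting material
2 | methyl 13,14,15,16-tetranorlabd-8-en-12-oate (5α-H, 10β-CH3) | C1CC(C)=C(CC(=O)OC)[C@@]2(C)CCCC(C)(C)[C@H]12 | intermediate
3 | methyl 7-oxo-13,14,15,16-tetranorlabd-8-en-12-oate | C1C(=O)C(C)=C(CC(=O)OC)[C@@]2(C)CCCC(C)(C)[C@H]12 | intermediate
4 | allyl bromide | C=CCBr | starting material
5 | lithium C7–C8 enolate of the 9α-H keto ester | C1C(O[Li])=C(C)[C@H](CC(=O)OC)[C@@]2(C)CCCC(C)(C)[C@H]12 | intermediate (not isolated)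
6 | methyl 8α-allyl-7-oxo-13,14,15,16-tetranorlabdan-12-oate (8β-CH3, 9α-H) | C1C(=O)[C@@](C)(CC=C)[C@H](CC(=O)OC)[C@@]2(C)CCCC(C)(C)[C@H]12 | intermediate
7 | methyl 8α-allyl-7β-hydroxy-13,14,15,16-tetranorlabdan-12-oate | C1[C@H](O)[C@@](C)(CC=C)[C@H](CC(=O)OC)[C@@]2(C)CCCC(C)(C)[C@H]12 | intermediate
8 | methyl 8α-allyl-7β-(tert-butyldimethylsilyloxy)-13,14,15,16-tetranorlabdan-12-oate | C1[C@H](O[Si](C)(C)C(C)(C)C)[C@@](C)(CC=C)[C@H](CC(=O)OC)[C@@]2(C)CCCC(C)(C)[C@H]12 | intermediate
9 | N-methoxy-N-methyl 8α-allyl-7β-(tert-butyldimethylsilyloxy)-13,14,15,16-tetranorlabdan-12-amide | C1[C@H](O[Si](C)(C)C(C)(C)C)[C@@](C)(CC=C)[C@H](CC(=O)N(C)OC)[C@@]2(C)CCCC(C)(C)[C@H]12 | intermediate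
10 | isopropenylmagnesium bromide | CC(=C)[Mg]Br | starting material
11 | isopropenyl ketone (C12 ketone, C13(CH3)=CH2; 8α-allyl, 7β-OTBS, 9α-H) | C1[C@H](O[Si](C)(C)C(C)(C)C)[C@@](C)(CC=C)[C@H](CC(=O)C(C)=C)[C@@]2(C)CCCC(C)(C)[C@H]12 | intermediate
12 | 6-6-7 tricyclic 13-en-12-one (9α-H, 8β-CH3, C15 on the α face of C8, 7β-OTBS) | C1[C@H](O[Si](C)(C)C(C)(C)C)[C@@]2(C)CC=C(C)C(=O)C[C@@H]2[C@@]2(C)CCCC(C)(C)[C@H]12 | intermediate
13 | lithium cross-conjugated dienolate of 12 (C11=C12–OLi) | C1[C@H](O[Si](C)(C)C(C)(C)C)[C@@]2(C)CC=C(C)C(O[Li])=C[C@@H]2[C@@]2(C)CCCC(C)(C)[C@H]12 | intermediate (not isolated)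
14 | 6-6-7 tricyclic cross-conjugated 9(11),13-dien-12-one (7β-OTBS) | C1[C@H](O[Si](C)(C)C(C)(C)C)[C@@]2(C)CC=C(C)C(=O)C=C2[C@@]2(C)CCCC(C)(C)[C@H]12 | intermediate (key-step precursor)
15 | tetracyclic oxyallyl zwitterion (C11–C12–C13) | C1[C@H](O[Si](C)(C)C(C)(C)C)[C@@]2(C)C[C@H]3[C@@]2(C=C([O-])[C+]3C)[C@@]2(C)CCCC(C)(C)[C@H]12 | intermediate (not isolated)
16 | tetracyclic 13-hydroxy-12-ketone (cyclobutane on the α face of ring B, C11 β, 13-OH trans to C15, 7β-OTBS) | C1[C@H](O[Si](C)(C)C(C)(C)C)[C@@]2(C)C[C@H]3[C@@]2(CC(=O)[C@]3(C)O)[C@@]2(C)CCCC(C)(C)[C@H]12 | intermediate (key-step product)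
17 | C12 p-toluenesulfonylhydrazone of 16 (N–N syn to C11) | C1[C@H](O[Si](C)(C)C(C)(C)C)[C@@]2(C)C[C@H]3[C@@]2(C/C(=N\NS(=O)(=O)c4ccc(C)cc4)[C@]3(C)O)[C@@]2(C)CCCC(C)(C)[C@H]12 | intermediate
18 | C12 vinyllithium, C13 lithium alkoxide | C1[C@H](O[Si](C)(C)C(C)(C)C)[C@@]2(C)C[C@H]3[C@@]2(C=C([Li])[C@]3(C)O[Li])[C@@]2(C)CCCC(C)(C)[C@H]12 | intermediate (not isolated)
19 | tetracyclic 11-en-13-ol (7β-OTBS) | C1[C@H](O[Si](C)(C)C(C)(C)C)[C@@]2(C)C[C@H]3[C@@]2(C=C[C@]3(C)O)[C@@]2(C)CCCC(C)(C)[C@H]12 | intermediate
20 | tetracyclic 13-ol 7β-silyl ether | C1[C@H](O[Si](C)(C)C(C)(C)C)[C@@]2(C)C[C@H]3[C@@]2(CC[C@]3(C)O)[C@@]2(C)CCCC(C)(C)[C@H]12 | intermediate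
21 | tetracyclic 7β,13-diol | C1[C@H](O)[C@@]2(C)C[C@H]3[C@@]2(CC[C@]3(C)O)[C@@]2(C)CCCC(C)(C)[C@H]12 | intermediate
22 | tetracyclic 13-hydroxy-7-ketone | C1C(=O)[C@@]2(C)C[C@H]3[C@@]2(CC[C@]3(C)O)[C@@]2(C)CCCC(C)(C)[C@H]12 | intermediate
23 | 13-O-trimethylsilyl ether of 22 | C1C(=O)[C@@]2(C)C[C@H]3[C@@]2(CC[C@]3(C)O[Si](C)(C)C)[C@@]2(C)CCCC(C)(C)[C@H]12 | intermediate
24 | lithium C6–C7 enolate of 23 | C1=C(O[Li])[C@@]2(C)C[C@H]3[C@@]2(CC[C@]3(C)O[Si](C)(C)C)[C@@]2(C)CCCC(C)(C)[C@H]12 | intermediate (not isolated)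
25 | C6–C7 enol acetate (7-acetoxy-6-ene, 13-OTMS) | C1=C(OC(C)=O)[C@@]2(C)C[C@H]3[C@@]2(CC[C@]3(C)O[Si](C)(C)C)[C@@]2(C)CCCC(C)(C)[C@H]12 | intermediate
26 | 6α,7α-epoxy-7β-acetate (13-OTMS) | O1[C@H]2[C@]1(OC(C)=O)[C@@]3(C)C[C@H]4[C@@]3(CC[C@]4(C)O[Si](C)(C)C)[C@@]3(C)CCCC(C)(C)[C@H]23 | intermediate
27 | 6β-acetoxy-7-ketone 13-O-trimethylsilyl ether | CC(=O)O[C@@H]1C(=O)[C@@]2(C)C[C@H]3[C@@]2(CC[C@]3(C)O[Si](C)(C)C)[C@@]2(C)CCCC(C)(C)[C@H]12 | intermediate (not isolated)
28 | CNP0330581.1 (6β-acetoxy, 7-oxo, 8β-CH3, cyclobutane C8/C9/C14/C15 on the α face, 13-OH trans to C15, 5α-H, 10β-CH3) | CC(=O)O[C@@H]1C(=O)[C@@]2(C)C[C@H]3[C@@]2(CC[C@]3(C)O)[C@@]2(C)CCCC(C)(C)[C@H]12 | target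

**Totals**
Total step count: 19. Longest linear sequence: 19 steps (from 1).

**Steps most likely to fail**

1. Step 10. The excited dienone may instead isomerise at C13=C14 to the strained E-enone and add water at C14. The zwitterion may also undergo a 1,2-shift (cyclobutane enlargement) or lose a proton before water arrives, or be captured at C11 or on the face of C15.
 Fallback (known intramolecular enone–alkene [2+2] photocycloaddition, which forms C9–C14 and C8–C15): it sets out from 2 and returns at 22. Ester 2 would be reduced (LiAlH4, THF) to 13,14,15,16-tetranorlabd-8-en-12-ol F1 and converted (I2, PPh3, imidazole) into 12-iodo-13,14,15,16-tetranorlabd-8-ene F2. Lithiation (t-BuLi, Et2O, −78 °C) and addition (CeCl3) to methyl vinyl ketone would give labda-8,14-dien-13-ol F3. This addition has no facial bias, so the C13 epimer that matches the target would have to be separated by chromatography. Allylic oxidation at C7 (t-BuOOH, cat. Rh2(cap)4, CH2Cl2) would give 7-oxolabda-8,14-dien-13-ol F4. Irradiation (350 nm, MeCN) should then give the straight cycloadduct by 1,5-closure C9–C14 followed by C8–C15 on the α face of the enone, opposite the C10 methyl; this is ketone 22, and steps 16–19 follow unchanged.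

2. Step 19. The acetoxy group may migrate through the ionic path with retention, the epoxide may open to the diosphenol, or the axial 6β-acetate may epimerise during heating.
 Fallback (hydride reduction of a 6-ketone from the α face, which gives axial 6β-alcohols in 4,4,10-trimethyldecalins): it sets out from 23 and returns at 28. Ketone 23 would be converted (LDA; TBSCl) into the C6–C7 tert-butyldimethylsilyl enol ether F5. Hydroboration–oxidation (BH3·THF; NaBO3) on the α face would give the 6α-hydroxy-7β-silyloxy compound F6, and the periodinane of step 15 would give the 6-ketone F7. NaBH4 should deliver hydride from the α face (the β face is blocked by C19 and C20) to give the 6β-alcohol F8. Acetylation (Ac2O, DMAP, pyridine) would give the 6β-acetate F9, HF·pyridine would remove both silyl groups to give the 6β-acetoxy-7β,13-diol F10, and oxidation of the C7 alcohol as in step 15 would give 28.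

3. Step 3. Electron transfer to the methyl ester or its ammonolysis may compete, proton transfer from 6 to enolate 5 may lead to allylation at C6 or to unalkylated ketone, and facial selectivity at C8 may be incomplete.
 Fallback (regiospecific allylation of a silyl enol ether without dissolving metal): it sets out from 3 and returns at 6. Hydrogenation (H2, Pd/C, EtOAc) would give methyl 7-oxo-13,14,15,16-tetranorlabdan-12-oate F11. Thermodynamic silylation (TMSCl, NaI, Et3N, MeCN) would give the C7–C8 trimethylsilyl enol ether F12, separated from its C6–C7 isomer. Allylation with diallyl carbonate (Pd2(dba)3, dppe, THF, reflux) should then place the allyl group on the α face of C8 and give 6.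

**Further compounds**
F1 | step 10 | 13,14,15,16-tetranorlabd-8-en-12-ol | C1CC(C)=C(CCO)[C@@]2(C)CCCC(C)(C)[C@H]12
F2 | step 10 | 12-iodo-13,14,15,16-tetranorlabd-8-ene | C1CC(C)=C(CCI)[C@@]2(C)CCCC(C)(C)[C@H]12
F3 | step 10 | labda-8,14-dien-13-ol (C13 as in the target) | C1CC(C)=C(CC[C@](C=C)(C)O)[C@@]2(C)CCCC(C)(C)[C@H]12
F4 | step 10 | 7-oxolabda-8,14-dien-13-ol (C13 as in the target) | C1C(=O)C(C)=C(CC[C@](C=C)(C)O)[C@@]2(C)CCCC(C)(C)[C@H]12
F5 | step 19 | C6–C7 tert-butyldimethylsilyl enol ether of 23 | C1=C(O[Si](C)(C)C(C)(C)C)[C@@]2(C)C[C@H]3[C@@]2(CC[C@]3(C)O[Si](C)(C)C)[C@@]2(C)CCCC(C)(C)[C@H]12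
F6 | step 19 | 6α-hydroxy-7β-(tert-butyldimethylsilyloxy) 13-O-trimethylsilyl tetracycle | O[C@H]1[C@H](O[Si](C)(C)C(C)(C)C)[C@@]2(C)C[C@H]3[C@@]2(CC[C@]3(C)O[Si](C)(C)C)[C@@]2(C)CCCC(C)(C)[C@H]12
F7 | step 19 | 7β-(tert-butyldimethylsilyloxy)-6-ketone 13-O-trimethylsilyl tetracycle | O=C1[C@H](O[Si](C)(C)C(C)(C)C)[C@@]2(C)C[C@H]3[C@@]2(CC[C@]3(C)O[Si](C)(C)C)[C@@]2(C)CCCC(C)(C)[C@H]12
F8 | step 19 | 6β-hydroxy-7β-(tert-butyldimethylsilyloxy) 13-O-trimethylsilyl tetracycle | O[C@@H]1[C@H](O[Si](C)(C)C(C)(C)C)[C@@]2(C)C[C@H]3[C@@]2(CC[C@]3(C)O[Si](C)(C)C)[C@@]2(C)CCCC(C)(C)[C@H]12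
F9 | step 19 | 6β-acetoxy-7β-(tert-butyldimethylsilyloxy) 13-O-trimethylsilyl tetracycle | CC(=O)O[C@@H]1[C@H](O[Si](C)(C)C(C)(C)C)[C@@]2(C)C[C@H]3[C@@]2(CC[C@]3(C)O[Si](C)(C)C)[C@@]2(C)CCCC(C)(C)[C@H]12
F10 | step 19 | 6β-acetoxy tetracyclic 7β,13-diol | CC(=O)O[C@@H]1[C@H](O)[C@@]2(C)C[C@H]3[C@@]2(CC[C@]3(C)O)[C@@]2(C)CCCC(C)(C)[C@H]12
F11 | step 3 | methyl 7-oxo-13,14,15,16-tetranorlabdan-12-oate (8β-CH3, 8α-H, 9α-H) | C1C(=O)[C@H](C)[C@H](CC(=O)OC)[C@@]2(C)CCCC(C)(C)[C@H]12
F12 | step 3 | C7–C8 trimethylsilyl enol ether of F11 | C1C(O[Si](C)(C)C)=C(C)[C@H](CC(=O)OC)[C@@]2(C)CCCC(C)(C)[C@H]12
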